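Chromene numbering: O1, C2, C3, C4 (ketone), C4a, C5 (enol), C6, C7 (ketone), C8 (quaternary), C8a. Ring A is the carbocycle C4a–C8a and ring B the dihydropyranone.
Retrosynthesis cuts O1–C8a (ring B), then C4a–C8a (ring A), then C5–C6, C6–C7 and the two C8–CH2 bonds. This leaves lavandulol, a malonate, prenyl bromide, 3-phenylglutaric anhydride and a propionate aldol unit.
Enabling feature: C7 and C5 of ring A and C4 of ring B lie 1,3,5 along the chain C7–C6–C5–C4a–C4, so they can be kept as a 4-pyranone whose ring oxygen links C7 to C4. Its only CH, C4a, sits five bonds from a methyl ester on C8, and that ester carbon becomes C8a.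
Forward order: acyclic keto diester, then the temporary pyranone, then ring A (pyranone consumed), then ring B.
Stereochemistry: the side-chain centre comes from (R)-lavandulol, C8 from a catalyst-controlled phase-transfer prenylation, the benzylic centre from desymmetrising methanolysis of the anhydride, and C2 and C3 from an Evans syn aldol. The C2–O bond is never broken.

Key step: step 18

Assumption: in steps 3 and 6 the sense of induction depends on the choice between pseudoenantiomeric cinchona catalysts. The catalyst named is taken to give the drawn configuration; otherwise its pseudoenantiomer is used.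
Remark: lavandulyl = 5-methyl-2-(prop-1-en-2-yl)hex-4-en-1-yl, prenyl = 3-methylbut-2-en-1-yl, TBS = tert-butyldimethylsilyl. The lavandulyl stereocentre is never touched; its descriptor changes from R (1, 2) to S (from 4 on) only through CIP priorities. Polycarbonyl compounds are drawn as one tautomer.

Step 1
Reactants: 1 (R)-lavandulol
Product: 2 (R)-lavandulyl iodide
Conditions: PPh3, I2, imidazole, CH2Cl2, 0 °C → rt
Reagents that add atoms: iodine, SMILES II
Why: Appel-type iodination proceeds by SN2 displacement of the oxyphosphonium group at the primary carbon, so the neighbouring stereocentre and both alkenes should stay untouched.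

Step 2
Reactants: 3 tert-butyl methyl malonate; 2 (R)-lavandulyl iodide
Product: 4 tert-butyl methyl 2-[(S)-lavandulyl]malonate (both epimers at the malonate CH)
Conditions: 3 (1.5 equiv), NaH, DMF, 0 °C; then 2, 60 °C
Reagents that add atoms: none
Why: Malonic ester alkylation with the soft sodium enolate should favour SN2 over E2 on the β-branched primary iodide, an excess of 3 holds back double alkylation, and the new malonate CH is an epimer mixture that is erased in step 3.

Step 3
Reactants: 4 tert-butyl methyl 2-[(S)-lavandulyl]malonate; 5 prenyl bromide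
Product: 6 1-tert-butyl 3-methyl (2S)-2-[(S)-lavandulyl]-2-prenylmalonate
Conditions: 5 (1.5 equiv), N-(9-anthracenylmethyl)cinchonidinium chloride (10 mol %), 50% aq KOH, toluene, −20 °C
Reagents that add atoms: none
Why: Asymmetric phase-transfer alkylation of an α-monosubstituted tert-butyl methyl malonate, in which the chiral ammonium cation pairs with the planar enolate, tells the large tert-butoxycarbonyl from the small methoxycarbonyl group and exposes one face to prenyl bromide, which sets C8, while the minor C8 epimer is a diastereomer that chromatography can remove.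

Step 4
Reactants: 6 quaternary tert-butyl methyl malonate
Product: 8 half acid (2R)-2-(methoxycarbonyl)-5-methyl-2-[(S)-lavandulyl]hex-4-enoic acid, via trimethylsilyl ester 7 (not isolated)
Conditions: TMSOTf, 2,6-lutidine, CH2Cl2, 0 °C → rt; then H2O
Reagents that add atoms: none
Why: Silyl-triflate-induced cleavage of a tert-butyl ester occurs by alkyl–oxygen fission with loss of isobutene under lutidine buffering, so the methyl ester survives and no free strong acid is present that could lactonise the acid onto the prenyl alkene.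

Step 5
Reactants: 8 half acid
Product: 9 methyl (2S)-2-(chlorocarbonyl)-5-methyl-2-[(S)-lavandulyl]hex-4-enoate
Conditions: 1-chloro-N,N,2-trimethylprop-1-en-1-amine, CH2Cl2, 0 °C → rt; concentrated and used crude
Reagents that add atoms: 1-chloro-N,N,2-trimethylprop-1-en-1-amine (Ghosez reagent), SMILES CC(C)=C(Cl)N(C)C
Why: Acid chloride formation with the α-chloroenamine is neutral and releases no HCl, which protects the three alkenes, and the α-carbon has no hydrogen so that neither ketene formation nor epimerisation is possible.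

Step 6
Reactants: 10 3-phenylglutaric anhydride
Product: 11 (3S)-5-methoxy-5-oxo-3-phenylpentanoic acid
Conditions: MeOH (10 equiv), quinidine-derived 3,5-bis(trifluoromethyl)benzenesulfonamide catalyst (10 mol %), MTBE, −20 °C
Reagents that add atoms: methanol, SMILES CO
Why: Organocatalytic desymmetrising alcoholysis of a prochiral cyclic anhydride, in which the quinuclidine nitrogen activates methanol while the sulfonamide N–H binds one of the two enantiotopic carbonyl groups, which sets the benzylic stereocentre.

Step 7
Reactants: 11 (S)-hemiester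
Product: 12 methyl (3S)-4-iodo-3-phenylbutanoate
Conditions: PhI(OAc)2, I2, CH2Cl2, hν (tungsten lamp), reflux
Reagents that add atoms: iodine, SMILES II
Why: Suárez iododecarboxylation (a Hunsdiecker-type reaction) runs through the acyl hypoiodite and a primary radical that iodine should trap faster than a 1,2-phenyl shift can occur, and the stereocentre next to the radical carbon is not involved.

Step 8
Reactants: 12 methyl (3S)-4-iodo-3-phenylbutanoate; 9 acid chloride
Product: 14 dimethyl (2R,5S)-2-[(S)-lavandulyl]-3-oxo-5-phenyl-2-prenylheptanedioate, via alkylzinc iodide 13 (not isolated)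
Conditions: 12, activated Zn dust, LiCl, THF, 30 °C; then 9, Pd(PPh3)4 (5 mol %), THF, 0 °C → rt
Reagents that add atoms: none
Why: Zinc inserts into the primary C–I bond to give an ester-tolerant γ-zincio ester, and its palladium-catalysed Negishi acylation by the hindered acid chloride forms C6–C7 and stops at the ketone without touching a stereocentre.

Step 9
Reactants: 15 (S)-4-benzyl-3-propionyloxazolidin-2-one; 16 acetaldehyde
Product: 18 (4S)-4-benzyl-3-[(2S,3R)-3-hydroxy-2-methylbutanoyl]oxazolidin-2-one, via (Z)-dibutylboron enolate 17 (not isolated)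
Conditions: Bu2BOTf, Et3N, CH2Cl2, −78 → 0 °C; 16, −78 → 0 °C; pH 7 buffer, MeOH, 30% H2O2, 0 °C
Reagents that add atoms: none
Why: Evans syn aldol, in which the (Z)-boron enolate reacts through a Zimmerman–Traxler chair and the benzyl group of the auxiliary blocks one enolate face, which sets C3 as S and C2 as R in a syn relationship.

Step 10
Reactants: 18 syn aldol adduct
Product: 19 (4S)-4-benzyl-3-[(2S,3R)-3-(TBS-oxy)-2-methylbutanoyl]oxazolidin-2-one
Conditions: TBSOTf, 2,6-lutidine, CH2Cl2, 0 °C
Reagents that add atoms: tert-butyldimethylsilyl triflate, SMILES CC(C)(C)[Si](C)(C)OS(=O)(=O)C(F)(F)F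
Why: Silylation with the silyl triflate and a hindered pyridine base is fast at low temperature, which avoids retro-aldol cleavage and epimerisation of the β-hydroxy imide.

Step 11
Reactants: 19 silylated imide
Product: 20 (2R,3R)-3-(TBS-oxy)-2-methylbutan-1-ol
Conditions: LiBH4, H2O (1 equiv), Et2O, 0 °C; aq NaOH work-up
Reagents that add atoms: none
Why: Reductive removal of the auxiliary with lithium borohydride attacks the exocyclic imide carbonyl and gives the primary alcohol without enolisation, so C3 keeps its configuration.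

Step 12
Reactants: 20 primary alcohol
Product: 21 (2S,3R)-3-(TBS-oxy)-2-methylbutanal
Conditions: Dess–Martin periodinane, CH2Cl2, 0 °C → rt
Reagents that add atoms: none
Why: Dess–Martin oxidation works under non-basic conditions and stops at the aldehyde, so the α-stereocentre should not epimerise if 21 is used at once.

Step 13
Reactants: 21 aldehyde
Product: 22 tert-butyl{[(2R,3R)-5,5-dibromo-3-methylpent-4-en-2-yl]oxy}dimethylsilane
Conditions: CBr4, PPh3, CH2Cl2, 0 °C
Reagents that add atoms: carbon tetrabromide, SMILES BrC(Br)(Br)Br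
Why: The first stage of the Corey–Fuchs sequence is a Wittig-type dibromoolefination by a non-basic ylide, a standard way to homologate α-chiral aldehydes without epimerisation.

Step 14
Reactants: 22 dibromoalkene
Product: 24 (4R,5R)-5-(TBS-oxy)-4-methylhex-2-ynal, via lithium acetylide 23 (not isolated)
Conditions: n-BuLi (2.1 equiv), THF, −78 °C; DMF, −78 → 0 °C; poured into cold 10% aq KH2PO4/MTBE
Reagents that add atoms: N,N-dimethylformamide, SMILES CN(C)C=O
Why: The second stage of the Corey–Fuchs sequence (elimination and bromine–lithium exchange) gives the lithium acetylide, DMF formylates it, and the inverse quench into phosphate buffer keeps the liberated dimethylamine from adding to the ynal.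

Step 15
Reactants: 14 keto diester; 24 ynal
Product: 26 propargylic aldol adduct (C5 carbinol and C6 as diastereomer mixture; all other centres as in 14 and 24), via lithium enolate 25 (not isolated)
Conditions: LDA (1.05 equiv), THF, −78 °C; 24, −78 °C; AcOH quench at −78 °C; used crude
Reagents that add atoms: none
Why: Directed aldol addition, in which C8 carries no hydrogen and a ketone is more acidic than an ester, so LDA should give only the C6 enolate, which adds 1,2 to the slim and reactive ynal to form C5–C6, the two new stereocentres being erased in step 16 and the cold quench preventing lactonisation of the aldolate onto the side-chain ester.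

Step 16
Reactants: 26 aldol adduct
Product: 28 pyranone diester (2,3,6-trisubstituted 4-pyranone: C8 quaternary methyl ester at ring C2; (1S)-3-methoxy-3-oxo-1-phenylpropyl at ring C3; (2S,3R)-3-(TBS-oxy)butan-2-yl at ring C6), via ynedione 27 (not isolated)
Conditions: Dess–Martin periodinane, CH2Cl2, 0 °C; aq Na2S2O3 wash; crude 27, Ph3PAuNTf2 (5 mol %), CH2Cl2, rt
Reagents that add atoms: none
Why: Dess–Martin oxidation of the β-hydroxy ketone gives the 1-alkynyl 1,3-diketone, and carbophilic activation of the ynone lets the C7 oxygen add to the alkyne terminus C4 in a 6-endo-dig cycloisomerisation (the 5-exo mode would be anti-Michael), a known route to 4-pyranones that is neutral enough to leave C3 and the silyl ether alone.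

Step 17
Reactants: 28 pyranone diester
Product: 29 pyranone acid (28 with the side-chain CO2Me turned into CO2H; C8 methyl ester retained)
Conditions: LiOH (1.5 equiv), THF–H2O 3:1, 0 °C; 1 M HCl to pH 4
Reagents that add atoms: lithium hydroxide, SMILES [Li+].[OH-]
Why: Chemoselective saponification, in which the unhindered CH2CO2Me group should hydrolyse at 0 °C while the neopentyl-type ester on C8 and the trisubstituted pyranone do not react, and the resulting carboxylate removes the only other ester that C4a could reach through a six-membered ring and shuts off retro-Michael loss of the benzylic arm in step 18.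

Step 18
Reactants: 29 pyranone acid
Product: 31 ring A triketone acid (3S)-3-{(5S)-3-[(2S,3R)-3-(TBS-oxy)-2-methylbutanoyl]-2,4-dihydroxy-5-[(S)-lavandulyl]-6-oxo-5-prenylcyclohexa-1,3-dien-1-yl}-3-phenylpropanoic acid, via open-chain triketone 30 (not isolated)
Conditions: KOH (8 equiv), MeOH–H2O 4:1, 0 → 35 °C; cold 1 M HCl to pH 3
Reagents that add atoms: potassium hydroxide, SMILES [K+].[OH-]
Why: Hydroxide adds to the less shielded α-carbon of the pyranone (C4), the ring oxygen departs as the C7 enolate and proton shifts give the open 1,3,5-triketone 30 as its dianion next to the carboxylate, after which C4a, the central carbon of the C5/C4 diketonate, adds to the methyl ester on C8 and methoxide is lost, so that C4a–C8a is formed. The closest known reaction type is the base-induced change of ester-bearing 4-pyranones and of 3,5,7-trioxo esters into acylphloroglucinols, that is the Claisen (Dieckmann) mode of polyketide cyclisation. Ring A (C4a, C5, C6, C7, C8, C8a) closes in the 6-exo-trig mode, no other ring is formed and the pyranone ring disappears. No stereocentre is created; C8 has no α-hydrogen, the benzylic centre is safe because a carboxylate side chain cannot start an E1cB retro-Michael cleavage, and C3 is protected after ring opening because the C4 carbonyl is part of an enolate. The step needs C4a to pick the C8 ester: the aldol mode is closed because C8 bears no hydrogen, C6 could only make a four-membered ring, the one other ester within reach was turned into a carboxylate in step 17, and O-acylation by the C5 enolate oxygen is reversible in hydroxide whereas the C-acylated β-triketone is withdrawn as a stable enolate. The neopentyl-type ester should resist intermolecular saponification, and the strain between the quaternary C8 and the benzylic arm on neighbouring ring carbons of the flat pyranone is released on opening, which should favour the open form.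

Step 19
Reactants: 31 ring A triketone acid
Product: 33 target (3S)-3-{(2R,3S,8S)-5-hydroxy-2,3-dimethyl-8-[(S)-lavandulyl]-4,7-dioxo-8-prenyl-3,4,7,8-tetrahydro-2H-chromen-6-yl}-3-phenylpropanoic acid, via hydroxy triketone acid 32 (not isolated)
Conditions: 48% aq HF, MeCN, 0 °C → rt
Reagents that add atoms: none
Why: Acidic fluoride removes the silyl ether and the resulting δ-hydroxy β-diketone 32 undergoes the usual cyclodehydration to a 2,3-dihydro-4-pyranone, the hydroxyl adding to C8a because the C5–OH···O=C4 chelate holds the chain beside C8a and because the C5-closed isomer, a doubly activated vinylogous ester without that chelate, should be reopened by water in this medium, while C2 keeps its configuration since only its O–Si and O–H bonds change.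

Compound list
1 | (R)-lavandulol, (2R)-5-methyl-2-(prop-1-en-2-yl)hex-4-en-1-ol | C=C(C)[C@@H](CC=C(C)C)CO | starting material
2 | (R)-lavandulyl iodide, (5R)-6-iodo-2-methyl-5-(prop-1-en-2-yl)hex-2-ene | C=C(C)[C@@H](CC=C(C)C)CI | intermediate
3 | tert-butyl methyl malonate | COC(=O)CC(=O)OC(C)(C)C | starting material
4 | 1-tert-butyl 3-methyl 2-[(2S)-5-methyl-2-(prop-1-en-2-yl)hex-4-en-1-yl]propanedioate, epimers at the malonate CH | C=C(C)[C@@H](CC=C(C)C)CC(C(=O)OC)C(=O)OC(C)(C)C | intermediate
5 | prenyl bromide, 1-bromo-3-methylbut-2-ene | CC(C)=CCBr | starting material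
6 | 1-tert-butyl 3-methyl (2S)-2-[(2S)-5-methyl-2-(prop-1-en-2-yl)hex-4-en-1-yl]-2-(3-methylbut-2-en-1-yl)propanedioate | C=C(C)[C@@H](CC=C(C)C)C[C@@](C(=O)OC(C)(C)C)(CC=C(C)C)C(=O)OC | intermediate
7 | 1-methyl 3-trimethylsilyl (2S)-2-[(S)-lavandulyl]-2-prenylpropanedioate | C=C(C)[C@@H](CC=C(C)C)C[C@@](C(=O)O[Si](C)(C)C)(CC=C(C)C)C(=O)OC | intermediate
8 | (2R)-2-(methoxycarbonyl)-5-methyl-2-[(2S)-5-methyl-2-(prop-1-en-2-yl)hex-4-en-1-yl]hex-4-enoic acid | C=C(C)[C@@H](CC=C(C)C)C[C@@](C(=O)O)(CC=C(C)C)C(=O)OC | intermediate
9 | methyl (2S)-2-(chlorocarbonyl)-5-methyl-2-[(2S)-5-methyl-2-(prop-1-en-2-yl)hex-4-en-1-yl]hex-4-enoate | C=C(C)[C@@H](CC=C(C)C)C[C@@](C(=O)Cl)(CC=C(C)C)C(=O)OC | intermediate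
10 | 3-phenylglutaric anhydride, 4-phenyloxane-2,6-dione | O=C1CC(c2ccccc2)CC(=O)O1 | starting material
11 | (3S)-5-methoxy-5-oxo-3-phenylpentanoic acid | OC(=O)C[C@@H](CC(=O)OC)c1ccccc1 | intermediate
12 | methyl (3S)-4-iodo-3-phenylbutanoate | IC[C@@H](CC(=O)OC)c1ccccc1 | intermediate
13 | [(2S)-4-methoxy-4-oxo-2-phenylbutyl]zinc iodide | I[Zn]C[C@@H](CC(=O)OC)c1ccccc1 | intermediate
14 | dimethyl (2R,5S)-2-[(S)-lavandulyl]-2-(3-methylbut-2-en-1-yl)-3-oxo-5-phenylheptanedioate | C=C(C)[C@@H](CC=C(C)C)C[C@@](C(=O)C[C@@H](CC(=O)OC)c1ccccc1)(CC=C(C)C)C(=O)OC | intermediate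
15 | (S)-4-benzyl-3-propionyloxazolidin-2-one | CCC(=O)N1[C@@H](Cc2ccccc2)COC1=O | starting material
16 | acetaldehyde | CC=O | starting material
17 | (Z)-dibutylboron enolate of 15 | C/C=C(\OB(CCCC)CCCC)N1[C@@H](Cc2ccccc2)COC1=O | intermediate
18 | (4S)-4-benzyl-3-[(2S,3R)-3-hydroxy-2-methylbutanoyl]-1,3-oxazolidin-2-one | O=C([C@@H](C)[C@@H](C)O)N1[C@@H](Cc2ccccc2)COC1=O | intermediate
19 | (4S)-4-benzyl-3-[(2S,3R)-3-(tert-butyldimethylsilyloxy)-2-methylbutanoyl]-1,3-oxazolidin-2-one | O=C([C@@H](C)[C@@H](C)O[Si](C)(C)C(C)(C)C)N1[C@@H](Cc2ccccc2)COC1=O | intermediate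
20 | (2R,3R)-3-(tert-butyldimethylsilyloxy)-2-methylbutan-1-ol | OC[C@@H](C)[C@@H](C)O[Si](C)(C)C(C)(C)C | intermediate
21 | (2S,3R)-3-(tert-butyldimethylsilyloxy)-2-methylbutanal | O=C[C@@H](C)[C@@H](C)O[Si](C)(C)C(C)(C)C | intermediate
22 | tert-butyl{[(2R,3R)-5,5-dibromo-3-methylpent-4-en-2-yl]oxy}dimethylsilane | BrC(Br)=C[C@@H](C)[C@@H](C)O[Si](C)(C)C(C)(C)C | intermediate
23 | lithium acetylide of (3R,4R)-4-(tert-butyldimethylsilyloxy)-3-methylpent-1-yne | [Li]C#C[C@@H](C)[C@@H](C)O[Si](C)(C)C(C)(C)C | intermediate
24 | (4R,5R)-5-(tert-butyldimethylsilyloxy)-4-methylhex-2-ynal | O=CC#C[C@@H](C)[C@@H](C)O[Si](C)(C)C(C)(C)C | intermediate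
25 | lithium C6–C7 enolate of 14 | C=C(C)[C@@H](CC=C(C)C)C[C@@](C(O[Li])=C[C@@H](CC(=O)OC)c1ccccc1)(CC=C(C)C)C(=O)OC | intermediate
26 | aldol adduct of 14 and 24: 14 bearing at C6 a (4R,5R)-5-(TBS-oxy)-1-hydroxy-4-methylhex-2-yn-1-yl group, mixture at C5 and C6 | C=C(C)[C@@H](CC=C(C)C)C[C@@](C(=O)C(C(O)C#C[C@@H](C)[C@@H](C)O[Si](C)(C)C(C)(C)C)[C@@H](CC(=O)OC)c1ccccc1)(CC=C(C)C)C(=O)OC | intermediate
27 | ynedione: 26 with the C5 carbinol oxidised to the ketone | C=C(C)[C@@H](CC=C(C)C)C[C@@](C(=O)C(C(=O)C#C[C@@H](C)[C@@H](C)O[Si](C)(C)C(C)(C)C)[C@@H](CC(=O)OC)c1ccccc1)(CC=C(C)C)C(=O)OC | intermediate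
28 | methyl (2R)-2-{6-[(2S,3R)-3-(tert-butyldimethylsilyloxy)butan-2-yl]-3-[(1S)-3-methoxy-3-oxo-1-phenylpropyl]-4-oxo-4H-pyran-2-yl}-5-methyl-2-[(S)-lavandulyl]hex-4-enoate | C=C(C)[C@@H](CC=C(C)C)C[C@@](C1=C([C@@H](CC(=O)OC)c2ccccc2)C(=O)C=C(O1)[C@@H](C)[C@@H](C)O[Si](C)(C)C(C)(C)C)(CC=C(C)C)C(=O)OC | intermediate
29 | (3S)-3-{6-[(2S,3R)-3-(tert-butyldimethylsilyloxy)butan-2-yl]-2-[(2R)-quaternary methyl ester carbon bearing (S)-lavandulyl and prenyl]-4-oxo-4H-pyran-3-yl}-3-phenylpropanoic acid | C=C(C)[C@@H](CC=C(C)C)C[C@@](C1=C([C@@H](CC(=O)O)c2ccccc2)C(=O)C=C(O1)[C@@H](C)[C@@H](C)O[Si](C)(C)C(C)(C)C)(CC=C(C)C)C(=O)OC | intermediate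
30 | open-chain C7,C5,C4-triketone acid with the C8 methyl ester (drawn neutral, C6 undefined) | C=C(C)[C@@H](CC=C(C)C)C[C@@](C(=O)C([C@@H](CC(=O)O)c1ccccc1)C(=O)CC(=O)[C@@H](C)[C@@H](C)O[Si](C)(C)C(C)(C)C)(CC=C(C)C)C(=O)OC | intermediate
31 | (3S)-3-{(5S)-3-[(2S,3R)-3-(tert-butyldimethylsilyloxy)-2-methylbutanoyl]-2,4-dihydroxy-5-[(S)-lavandulyl]-5-(3-methylbut-2-en-1-yl)-6-oxocyclohexa-1,3-dien-1-yl}-3-phenylpropanoic acid | C=C(C)[C@@H](CC=C(C)C)C[C@]1(CC=C(C)C)C(=O)C([C@@H](CC(=O)O)c2ccccc2)=C(O)C(C(=O)[C@@H](C)[C@@H](C)O[Si](C)(C)C(C)(C)C)=C1O | intermediate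
32 | 31 with the free C2 hydroxyl, (2S,3R)-3-hydroxy-2-methylbutanoyl at C4a | C=C(C)[C@@H](CC=C(C)C)C[C@]1(CC=C(C)C)C(=O)C([C@@H](CC(=O)O)c2ccccc2)=C(O)C(C(=O)[C@@H](C)[C@@H](C)O)=C1O | intermediate
33 | (3S)-3-{(2R,3S,8S)-5-hydroxy-2,3-dimethyl-8-[(2S)-5-methyl-2-(prop-1-en-2-yl)hex-4-en-1-yl]-8-(3-methylbut-2-en-1-yl)-4,7-dioxo-3,4,7,8-tetrahydro-2H-chromen-6-yl}-3-phenylpropanoic acid (CNP0150579.2) | C=C(C)[C@@H](CC=C(C)C)C[C@]1(CC=C(C)C)C(=O)C([C@@H](CC(=O)O)c2ccccc2)=C(O)C2=C1O[C@H](C)[C@H](C)C2=O | target

Total step count: 19. Longest linear sequence: 11 steps (9–19; steps 1–5, 8 and 15–19 are equally long).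

Steps most likely to fail

Step 18. Attack of hydroxide on the crowded pyranone may be slower than removal of the vinylogously acidic hydrogen at C3. That would lead to loss of silanolate or to epimerisation at C3. Closure on the hindered ester may also lag behind hydrolytic cleavage of the polyketone chain. The fallback sets out from 29 and comes back at 32. The silyl ether is taken off first (HF·pyridine, THF, 0 °C) to give the hydroxy pyranone acid F1. Its α-carbon C4 is less shielded, and in base its C2 oxygen is an alkoxide that cannot leave. Aqueous-methanolic KOH should then open it to the open-chain hydroxy triketone acid F2. Dieckmann closure of F2 gives 32 directly, and on acidification 32 goes on to 33 as in step 19.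

Step 19. The liberated hydroxyl may close on the less hindered C5 instead of C8a, and a long stay in acid may epimerise C3 to the trans series. The fallback sets out from 31 and comes back at 33.
- Trimethylsilyldiazomethane (toluene–MeOH, 0 °C) should esterify the acid and methylate only the free, non-chelated C7 enol. This gives the 7-O-methyl ether methyl ester F3. Ring A is then frozen as the 2,4-dienone whose C5–OH is chelated to C4=O, and the acyl chain is pinned beside C8a.
- Aqueous HF in MeCN then gives the desilylated hydroxy compound F4 and, by cyclodehydration, the 7-methoxychromane-4,5-dione methyl ester F5.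
- Lithium iodide in refluxing ethyl acetate removes both O-methyl groups by SN2 attack at the methyl carbons without base, and acidic work-up gives 33.

Step 3. The ion pair may show poor facial selectivity, because both substituents on C8 are large and the resident lavandulyl centre may be mismatched with the catalyst. The methyl ester may also be partly saponified by the concentrated base. The fallback sets out from 2 and comes back at 8. Dimethyl malonate is alkylated with 2 (NaH, DMF) to give dimethyl lavandulylmalonate F6. Prenylation with 5 (NaH, THF) gives the prochiral dimethyl lavandulyl(prenyl)malonate F7. A hydrolase chosen by screening (pig liver esterase, pH 7 buffer with DMSO) hydrolyses the pro-S ester group, which gives the half acid 8 without the tert-butyl ester detour. The wrong C8 epimer is a diastereomer and can be removed as an amine salt.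

Further compounds
F1 | step 18 | hydroxy pyranone acid, 29 without the silyl group | C=C(C)[C@@H](CC=C(C)C)C[C@@](C1=C([C@@H](CC(=O)O)c2ccccc2)C(=O)C=C(O1)[C@@H](C)[C@@H](C)O)(CC=C(C)C)C(=O)OC
F2 | step 18 | open-chain hydroxy triketone acid, 30 without the silyl group | C=C(C)[C@@H](CC=C(C)C)C[C@@](C(=O)C([C@@H](CC(=O)O)c1ccccc1)C(=O)CC(=O)[C@@H](C)[C@@H](C)O)(CC=C(C)C)C(=O)OC
F3 | step 19 | 7-O-methyl ether methyl ester of 31 | C=C(C)[C@@H](CC=C(C)C)C[C@]1(CC=C(C)C)C(OC)=C([C@@H](CC(=O)OC)c2ccccc2)C(O)=C(C(=O)[C@@H](C)[C@@H](C)O[Si](C)(C)C(C)(C)C)C1=O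
F4 | step 19 | desilylated hydroxy compound from F3 | C=C(C)[C@@H](CC=C(C)C)C[C@]1(CC=C(C)C)C(OC)=C([C@@H](CC(=O)OC)c2ccccc2)C(O)=C(C(=O)[C@@H](C)[C@@H](C)O)C1=O
F5 | step 19 | 7-methoxychromane-4,5-dione methyl ester, (2R,3S,8S) ring system of 33 with C7–OMe and CO2Me | C=C(C)[C@@H](CC=C(C)C)C[C@]1(CC=C(C)C)C(OC)=C([C@@H](CC(=O)OC)c2ccccc2)C(=O)C2=C1O[C@H](C)[C@H](C)C2=O
F6 | step 3 | dimethyl 2-[(S)-lavandulyl]malonate | C=C(C)[C@@H](CC=C(C)C)CC(C(=O)OC)C(=O)OC
F7 | step 3 | dimethyl 2-[(S)-lavandulyl]-2-prenylmalonate | C=C(C)[C@@H](CC=C(C)C)CC(CC=C(C)C)(C(=O)OC)C(=O)OC
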